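- I started with the easy step: once c(Q) is held at its charge, Z leaves by first-order routes.

    Z → D (k1 = 0.0074 s⁻¹)
    Z → X (k2 = 0.014 s⁻¹)
    Q → L (k3 = 1.9 × 10⁻⁵ s⁻¹)
    Q + X → Q + J (k4 = 27 M⁻¹ s⁻¹)
    Z + Q → Z.Q (k5 = 3.5 M⁻¹ s⁻¹)

all flasks: Q 0.75 mM; time 50 s
- east: Z 0.60 mM
- north-west: Z 1.2 mM
- south-east: Z 2.5 mM
- north-east: Z 5.0 mM
- west: Z 10 mM

* [J] at the end for east, north-west, south-east, north-east, west, in this order
* the shape of the row from first to last (rises all the way / hardly changes / falls, then rises / rises, then falls / falls all the way)

- "hardly changes" means that all values lie within two and a half points (for a concentration: within two and a half percent of the largest)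
- run time (east): 50 s

- I added the constants of the routes to D, to X and to Z.Q, which gave 0.0240 s⁻¹; I dropped Q → L, which is slower than capture even in east.
- Z therefore stood in the flask for an effective time W of 29.1 s out of 50 s, W being the area under c(Z) divided by its charge.
- For west, the capture constant times the charge of Z times W gave 1.02; this is the capture number N, and exp(−N) is my estimate of the share of the charged Q still free at the end.
- The same number was 0.0611 in east and 0.509 in north-east.
- One number could not give J, which also needs a scale. With the charged catalyst, X goes at the pseudo-first-order constant 0.0203 s⁻¹, and the chain Z → X → J then turns 17.6% of the charged Z into J.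
- I let N bend that scale: X meets about the catalyst left after half of the capture, so I multiplied by exp(−N/2).
- That gave 0.102 mM for east and 1.06 mM for west, and my row rises all the way, since half of N stays below 1 even in west.
- The forecast gave 0.102 mM, 0.198 mM, 0.384 mM, 0.667 mM and 1 mM, a row that rises all the way, and said “J still rises throughout, though less than proportionally.”
- The simulation gave 0.102 mM, 0.198 mM, 0.384 mM, 0.669 mM and 1.00 mM, a row that rises all the way.
- In west, capture of Q by Z and the short time act together to hold J at 1.00 mM: without capture the run gave 1.83 mM, and the tenfold time gave 5.41 mM. In west, capture is a part of the reason, and the time is at most the largest single effect. In west exp(−N) reads 36.1%, and Q stood at 35.5% at 50.0 s. In north-east exp(−N) reads 60.1%, and Q stood at 59.7% at 50.0 s.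

(The rate constants are invented.)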